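## The problem

CNP0298733.1 (30) is a labdane built on a decalin: ring A (C1–C5, C10) and ring B (C5–C10) share the C5–C10 bond. A γ-lactone joins C19 on C4 to O6, an oxolane (ring C: O, C9, C11, C12, C13) is spiro-fused to ring B at C9, and a butyrolactone (ring D: C13, C14, C15, O, C16) is spiro-fused to ring C at C13. C17 is the methyl on C8, C18 the methyl on C4, and C20 on C10 is a CH2OAc group. Seven stereocentres must be set (4S,5S,6R,8R,9R,10S,13R); four are fully substituted (C4, C9, C10, C13), and C9 and C10 are bonded to each other. As drawn, H5, the C19 carbonyl, O6 and C20 all lie on one face, so rings A and B are cis-fused and the C6 branch on C5 is trans to C19 on ring A; a small or planar C19 precursor on C4 would be expected to steer bond formation at C5 to the other face. C13 and C8 are too remote to be controlled by the rings and must arrive in enantiopure building blocks; C4 can control C5, C5 can control C6, and C5 and C6 together can control C10 and C9 when ring B closes. The acetate and the two lactones exclude strong base, organometallics and hydrides stronger than borohydride late in the route, and the 19,6-lactone, which closes only when ring B leaves its chair, is best made last. The enabling feature is that C9, the ether carbon of ring C, is bonded to quaternary C10 and that C20 on C10 is syn to O6: a cyclic enol ether O6–C20=C10 can attack an oxocarbenium ion at C9 from within, closing ring B and fixing C10 through the tether.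

## Retrosynthesis

**Lactone and C19.** The acyl–O6 bond is cut last (30 to hydroxy acid 29), so the one strained ring is not carried through the synthesis. The carboxyl is traced to a phenyl group (28 from 27), with O6 as a chloroacetate and O20 already acetylated (27 from 26 from diol 25). Phenyl is preferred to an ester or nitrile for three reasons: it is the larger group on C4 and directs the C5–C6 bond to the face this target needs; it cannot lactonise onto the C20 hydroxyl of 25; and in 27 every oxygen-bearing carbon is acylated or fully substituted, so RuO4 has only the arene to attack. The forward steps must acetylate the primary hydroxyl selectively, degrade the arene, and acylate a hindered secondary alcohol intramolecularly.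

**C20–O6 bridge.** Diol 25 comes from the bridged methyl acetal 23 by hydrolysis to lactol 24 and reduction. This is the natural exit from the key step, because C20 leaves it at the aldehyde oxidation level and needs only borohydride.

**C9–C10 (key step).** In 23 the C9–C10 bond and the C20–OMe bond are cut together, giving 22, which holds ring A, the O6–C20=C10 dihydrofuran and the ring C methyl ketal. This cut removes ring B, both adjacent quaternary centres and the C9/C10 stereochemistry at once; a cut at C5–C10 or C8–C9 would leave the C9–C10 bond to be made intermolecularly. The forward reaction must ionise the ketal without destroying the enol ether and must close a six-membered ring between two fully substituted carbons.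

**Enol ether.** The O6–C20 bond of 22 is opened to lactol 21, the cyclic form of the C20 aldehyde 20 with a free 6-hydroxyl. C20 is disconnected from C10 as a one-carbon homologation of ketone 18 through the methyl enol ether 19. Dehydrating the lactol under basic conditions is chosen over acid-catalysed acetal exchange, because only that route lets the C9 ketal and the C8 stereocentre pass untouched.

**C5–C6.** Ketone 18 is cut between C5 and C6 into enol silane 17 and aldehyde 15. This is the convergent point, joining ring A to the complete C6–C16 chain. The forward aldol must add anti to the phenyl group (C5) and through an open transition state (syn aldol, C6) under conditions that do not ionise the ketal, so it is run under fluoride catalysis and not with a Lewis acid.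

**C4.** Enol silane 17 comes from 3-methylcyclohex-2-en-1-one 16 by enantioselective conjugate addition of phenyl and O-silylation of the enolate. This fixes both the quaternary centre and the enolate regiochemistry in one step.

**Aldehyde 15.** The aldehyde is the ozonolysis product of alkene 14. The ketal O–C9 bond of 14 is cut back to the homopropargylic alcohol 13: an alkyne between C9 and C11 is a ketone equivalent that the C13 hydroxyl unmasks regiospecifically. Lactone D of 13 arises by transacylation within dioxolanone 12.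

**C12–C13.** Dioxolanone 12 is cut at C12–C13 into the malic-acid-derived dioxolanone 11 and propargylic bromide 7. Enolate alkylation with self-regeneration of the stereocentre sets C13 with certainty, and the electrophile is activated.

**Building blocks.** Dioxolanone 11 comes from (R)-malic acid 8 through acid 9 and alcohol 10. Bromide 7 comes from the Evans imide 1 through 2, 3, 4, 5 and 6, with C8 set by auxiliary-controlled allylation.

## Roads not taken

Alternative 1: Ring C is cut at O–C13 and C13–C14. In the forward sense Rh2(OAc)4 decomposes the C13 diazo thioester A1; the carbenoid is captured by the oxygen of the C9 allyl ether and the allyl group shifts from oxygen to C13 by a [2,3] rearrangement, giving A2. Ozonolysis, reduction and lactonisation would then finish ring D. Its merits are that ring C and the C13 quaternary centre form in one step on the finished tricyclic lactone, and no acid-labile ketal or enol ether is ever carried; in that respect it is gentler than the chosen plan. Its weakness is that it presupposes the hardest part: the C9–C10 bond, the cis ring fusion and a tertiary allyl ether at the most hindered carbon. C13 would be set only by the facial preference of a five-membered oxonium ylide with distant stereocentres to guide it, and C–H insertion and [1,2] shift compete. Against this the chosen plan sets C13 from (R)-malic acid and makes the C9–C10 bond in the same step that fixes C9 and C10.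

Alternative 2: Rings A and B are cut at C5–C10 and C3–C4. Heating triene A3 at 180 °C would give adduct A4 by an intramolecular Diels–Alder reaction. On bond count it is the better step: two rings, two C–C bonds and the C4, C5 and C10 centres in one operation, with C19 present as an ester from the start and a Z-diene naturally leading to a cis ring fusion. The weak points are that both new bonds end on fully substituted carbons, and that the diene terminus C10 carries C20 and the spiro C9, so the s-cis conformer is strained and hydrogen shifts compete at the temperature required. The relation of C5 and C10 to C6 would rest on the conformational preference of the tether and not on a covalent constraint. The C1=C2 alkene must then be reduced, and A3 is long to make. The chosen plan forms fewer bonds in its key step, but runs at −78 °C and fixes C10 by a tether.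

Alternative 3: The O6–C20 bond is cut as a C–H functionalisation. PhI(OAc)2 and I2 under light would convert the 6-hydroxyl of A5 into its hypoiodite; the oxygen radical abstracts hydrogen from the C10 methyl group and the iodide closes to the ether A6. This is the best-precedented key step of the four, and it lets C20 remain a plain methyl group through a classical decalin synthesis; on reliability of the key step it is superior to the chosen plan. It leaves more to do afterwards: the ether holds C20 at the alcohol level in a ring that must be cleaved regioselectively or re-oxidised. Rings C and D must still be built by adding carbon to a C9 ketone flanked by quaternary C10, from the face syn to the bridge. The cis fusion and the C4/C5 relationship also have to be solved separately. The chosen plan delivers rings A to D in the key step, with C20 as an acetal that opens by hydrolysis and reduction.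

Key step: step 17

Assumption: the ketal-bearing compounds 14–22 form as C9 epimer mixtures (one epimer is written); both ionise to the same cation in step 17, and C19 is carried as a phenyl group until step 21.

## Route

Step 1
Reactants: 1 (4S)-4-benzyl-3-propanoyl-1,3-oxazolidin-2-one
Product: 2 (4S)-4-benzyl-3-[(2R)-2-methylpent-4-enoyl]-1,3-oxazolidin-2-one
Conditions: NaN(SiMe3)2, THF, −78 °C; allyl iodide, −78 → −40 °C
Reagents that add atoms: allyl iodide, C=CCI
Why: Evans alkylation: the chelated Z sodium enolate is allylated on the face away from the benzyl group, which sets C8 as R.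

Step 2
Reactants: 2 (4S)-4-benzyl-3-[(2R)-2-methylpent-4-enoyl]-1,3-oxazolidin-2-one
Product: 3 (2R)-2-methylpent-4-en-1-ol
Conditions: LiBH4, MeOH (1 equiv), Et2O, 0 °C
Reagents that add atoms: none
Why: Reductive cleavage of the N-acyl oxazolidinone; the auxiliary is recovered and the α-centre is not enolised.

Step 3
Reactants: 3 (2R)-2-methylpent-4-en-1-ol
Product: 4 (2R)-2-methylpent-4-enal
Conditions: TEMPO (10 mol %), PhI(OAc)2, CH2Cl2, 0 → 25 °C; washed solution used directly
Reagents that add atoms: none
Why: Nitroxyl-catalysed oxidation of a primary alcohol under non-basic conditions, so the α-stereocentre should be kept.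

Step 4
Reactants: 4 (2R)-2-methylpent-4-enal
Product: 5 (3R)-1,1-dibromo-3-methylhexa-1,5-diene
Conditions: CBr4, PPh3, CH2Cl2, 0 °C
Reagents that add atoms: carbon tetrabromide, BrC(Br)(Br)Br
Why: First stage of the Corey–Fuchs homologation (dibromomethylenation).

Step 5
Reactants: 5 (3R)-1,1-dibromo-3-methylhexa-1,5-diene
Product: 6 (4R)-4-methylhept-6-en-2-yn-1-ol
Conditions: n-BuLi (2.2 equiv), THF, −78 → 0 °C; (CH2O)n, 0 → 25 °C
Reagents that add atoms: formaldehyde (as paraformaldehyde), C=O
Why: Second stage of the Corey–Fuchs sequence gives the lithium acetylide, which adds to formaldehyde; the volatile terminal alkyne is never isolated.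

Step 6
Reactants: 6 (4R)-4-methylhept-6-en-2-yn-1-ol
Product: 7 (4R)-1-bromo-4-methylhept-6-en-2-yne
Conditions: CBr4, PPh3, CH2Cl2, 0 °C
Reagents that add atoms: carbon tetrabromide, BrC(Br)(Br)Br
Why: Appel bromination of a primary propargylic alcohol.

Step 7
Reactants: 8 (R)-malic acid
Product: 9 2-[(2R,4R)-2-tert-butyl-5-oxo-1,3-dioxolan-4-yl]acetic acid
Conditions: pivalaldehyde, TsOH·H2O (cat.), H2SO4 (cat.), pentane, reflux, water separator
Reagents that add atoms: pivalaldehyde, CC(C)(C)C=O
Why: Seebach acetalisation of the α-hydroxy acid unit; the cis dioxolanone is the thermodynamic, crystalline product and stores the C13 configuration in the new acetal centre.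

Step 8
Reactants: 9 2-[(2R,4R)-2-tert-butyl-5-oxo-1,3-dioxolan-4-yl]acetic acid
Product: 11 (2R,5R)-2-tert-butyl-5-[2-(tert-butyldimethylsilyloxy)ethyl]-1,3-dioxolan-4-one, via hydroxyethyl dioxolanone 10 (not isolated)
Conditions: BH3·SMe2, THF, 0 → 25 °C; MeOH; then t-BuMe2SiCl, imidazole, DMF, 0 °C
Reagents that add atoms: tert-butyldimethylsilyl chloride, CC(C)(C)[Si](C)(C)Cl
Why: Borane reduces the free carboxylic acid much faster than the dioxolanone carbonyl; the alcohol is silylated at once so that it cannot transacylate.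

Step 9
Reactants: 11 (2R,5R)-2-tert-butyl-5-[2-(tert-butyldimethylsilyloxy)ethyl]-1,3-dioxolan-4-one; 7 (4R)-1-bromo-4-methylhept-6-en-2-yne
Product: 12 (2R,5R)-2-tert-butyl-5-[2-(tert-butyldimethylsilyloxy)ethyl]-5-[(4R)-4-methylhept-6-en-2-yn-1-yl]-1,3-dioxolan-4-one
Conditions: LiN(i-Pr)2, THF, −78 °C; 7, N,N′-dimethylpropyleneurea, −78 → −40 °C
Reagents that add atoms: none
Why: Seebach alkylation with self-regeneration of the stereocentre: the lithium enolate is alkylated by the propargylic bromide opposite the tert-butyl group, so C12 replaces H13 with retention (13R).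

Step 10
Reactants: 12 (2R,5R)-2-tert-butyl-5-[2-(tert-butyldimethylsilyloxy)ethyl]-5-[(4R)-4-methylhept-6-en-2-yn-1-yl]-1,3-dioxolan-4-one
Product: 14 (2S,5R)-2-methoxy-2-[(2R)-pent-4-en-2-yl]-1,7-dioxaspiro[4.4]nonan-6-one (2R epimer also present), via hydroxy lactone 13 (not isolated)
Conditions: TsOH·H2O (0.2 equiv), MeOH, 40 °C; then (Ph3P)AuCl (2 mol %), AgOTf (2 mol %), 25 °C
Reagents that add atoms: methanol, CO
Why: Acidic methanol cleaves the silyl ether and the freed C15 hydroxyl transacylates the dioxolanone to the γ-lactone with loss of pivalaldehyde. The gold catalyst then adds the tertiary hydroxyl 5-endo-dig to the alkyne and methanol adds to the resulting dihydrofuran (tandem cycloisomerisation–hydroalkoxylation of a homopropargylic alcohol), placing the ketal carbon at C9 only.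

Step 11
Reactants: 14 (2S,5R)-2-methoxy-2-[(2R)-pent-4-en-2-yl]-1,7-dioxaspiro[4.4]nonan-6-one
Product: 15 (3R)-3-[(2S,5R)-2-methoxy-6-oxo-1,7-dioxaspiro[4.4]nonan-2-yl]butanal (ketal epimer also present)
Conditions: O3, CH2Cl2/MeOH, NaHCO3, −78 °C; PPh3, −78 → 25 °C
Reagents that add atoms: ozone, [O-][O+]=O
Why: Ozonolysis of the terminal alkene with reductive work-up; the medium is neutral and the ketal carbon bears no hydrogen.

Step 12
Reactants: 16 3-methylcyclohex-2-en-1-one
Product: 17 trimethyl{[(3S)-3-methyl-3-phenylcyclohex-1-en-1-yl]oxy}silane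
Conditions: PhLi, Et2AlCl, Et2O, 0 °C (gives PhAlEt2); Cu(O2C-2-C4H3S) (copper thiophene-2-carboxylate, 10 mol %), chiral aminophosphine ligand of the SimplePhos type (11 mol %, the enantiomer that gives the 3S centre), Et2O, −30 °C; then Me3SiOTf, −30 → 0 °C
Reagents that add atoms: phenyllithium, [Li]c1ccccc1; trimethylsilyl trifluoromethanesulfonate, C[Si](C)(C)OS(=O)(=O)C(F)(F)F
Why: Copper-catalysed enantioselective conjugate addition of an aryl alane to a β-methyl cyclohexenone sets the quaternary C4 under ligand control (4S); O-silylation of the aluminium enolate fixes the enolate at C5.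

Step 13
Reactants: 17 trimethyl{[(3S)-3-methyl-3-phenylcyclohex-1-en-1-yl]oxy}silane; 15 (3R)-3-[(2S,5R)-2-methoxy-6-oxo-1,7-dioxaspiro[4.4]nonan-2-yl]butanal
Product: 18 (2S,3S)-2-{(1R,3R)-3-[(2S,5R)-2-methoxy-6-oxo-1,7-dioxaspiro[4.4]nonan-2-yl]-1-[(trimethylsilyl)oxy]butyl}-3-methyl-3-phenylcyclohexan-1-one
Conditions: (Me2N)3S[Me3SiF2] (10 mol %), THF, −78 °C
Reagents that add atoms: none
Why: Fluoride-catalysed (Kuwajima–Noyori) aldol addition of an enol silane through an open antiperiplanar transition state. The aldehyde should approach C5 anti to the pseudo-axial phenyl group (5S, branch cis to the C4 methyl) with its chain turned away from C4 (syn aldol, 6R), and the aldolate is silylated by Me3SiF. No Lewis acid is present, so the ketal is not ionised.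

Step 14
Reactants: 18 (2S,3S)-2-{(1R,3R)-3-[(2S,5R)-2-methoxy-6-oxo-1,7-dioxaspiro[4.4]nonan-2-yl]-1-[(trimethylsilyl)oxy]butyl}-3-methyl-3-phenylcyclohexan-1-one
Product: 19 (2S,5R)-2-methoxy-2-{(2R,4R)-4-[(1R,2S)-6-(methoxymethylidene)-2-methyl-2-phenylcyclohexyl]-4-[(trimethylsilyl)oxy]butan-2-yl}-1,7-dioxaspiro[4.4]nonan-6-one (E/Z mixture)
Conditions: Ph3P(CH2OMe)Cl, KN(SiMe3)2, THF, 0 °C; then 18, 0 → 25 °C
Reagents that add atoms: (methoxymethyl)triphenylphosphonium chloride, COC[P+](c1ccccc1)(c1ccccc1)c1ccccc1.[Cl-]
Why: Wittig methoxymethylenation (one-carbon homologation of the C10 ketone); any enolisation should occur at the unhindered C1 methylene and be reversed on work-up, leaving C5 and the β-silyloxy group alone.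

Step 15
Reactants: 19 (2S,5R)-2-methoxy-2-{(2R,4R)-4-[(1R,2S)-6-(methoxymethylidene)-2-methyl-2-phenylcyclohexyl]-4-[(trimethylsilyl)oxy]butan-2-yl}-1,7-dioxaspiro[4.4]nonan-6-one
Product: 21 (2S,5R)-2-{(2R)-1-[(1R,7S,7aS)-3-hydroxy-7-methyl-7-phenyloctahydro-2-benzofuran-1-yl]propan-2-yl}-2-methoxy-1,7-dioxaspiro[4.4]nonan-6-one (mixture at C3 and C3a of the benzofuran), via silyloxy aldehyde 20 (not isolated)
Conditions: Hg(OAc)2, THF/H2O (10:1), 0 °C; aq. KI; then Bu4NF, AcOH, THF, 0 °C
Reagents that add atoms: water, O
Why: Oxymercuration of the enol ether in wet THF followed by iodide demercuration hydrolyses it to the aldehyde without acid, so the ketal survives. Fluoride then frees O6, which closes onto the aldehyde as the five-membered lactol.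

Step 16
Reactants: 21 (2S,5R)-2-{(2R)-1-[(1R,7S,7aS)-3-hydroxy-7-methyl-7-phenyloctahydro-2-benzofuran-1-yl]propan-2-yl}-2-methoxy-1,7-dioxaspiro[4.4]nonan-6-one
Product: 22 (2S,5R)-2-methoxy-2-{(2R)-1-[(1R,7S,7aR)-7-methyl-7-phenyl-1,4,5,6,7,7a-hexahydro-2-benzofuran-1-yl]propan-2-yl}-1,7-dioxaspiro[4.4]nonan-6-one (labdane numbering: 4S,5R,6R,8R,13R; C9 epimers)
Conditions: MsCl, Et3N, CH2Cl2, −40 → 25 °C
Reagents that add atoms: none
Why: Dehydration of a lactol through its mesylate or chloride with amine-induced loss of H10, as in the preparation of furanoid glycals. The medium stays basic, so the ketal and the new enol ether survive, and the C10 and C20 mixtures of 21 converge.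

Step 17
Reactants: 22 (2S,5R)-2-methoxy-2-{(2R)-1-[(1R,7S,7aR)-7-methyl-7-phenyl-1,4,5,6,7,7a-hexahydro-2-benzofuran-1-yl]propan-2-yl}-1,7-dioxaspiro[4.4]nonan-6-one
Product: 23 (4S,5R,6R,8R,9R,10R,13R,20R)-6,20:9,13-diepoxy-20-methoxy-4-phenyl-19-norlabdan-16,15-olide (5β-H, 6β-O, 8α-methyl, 9α-O, 4β-phenyl; either C20 anomer)
Conditions: Me3SiOTf (0.2 equiv), 2,6-di-tert-butyl-4-methylpyridine (0.3 equiv), CH2Cl2, −78 °C
Reagents that add atoms: none
Why: Me3SiOTf removes methoxide from the C9 ketal (either epimer) to give the five-membered oxocarbenium ion and Me3SiOMe; C10, the β-carbon of the O6-tethered cyclic enol ether, adds to C9, and the C20 oxocarbenium ion held in the two-atom bridge takes the methoxy group back from Me3SiOMe, regenerating the silyl triflate. The closest known reaction type is the Mukaiyama–Noyori addition of enol ethers and enol silanes to acetal-derived oxocarbenium ions, here intramolecular. Ring B (C5–C10) closes through a chair-like six-membered transition state, exo with respect to both the C9=O+ and the C10=C20 π bonds. C10 is set by the tether: C6 carries both O6 and C7, so C9 can only reach the face of C10 on which C7 lies, leaving C20 syn to O6 and H5 (10R here, which becomes the 10S centre of 30 by a change of priorities only). C9 is set by the chair: the ring C oxygen goes axial, anti to C20, because the alternative would place C11 and the spiro lactone 1,3-diaxial to the quaternary C4 (9R). C20 becomes an acetal centre of no consequence. The step needs the ketal to ionise in preference to protonation of the enol ether, and C–C bond formation to outrun loss of H8 from the cation; the silyl Lewis acid, the hindered pyridine base and −78 °C are chosen for that.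

Step 18
Reactants: 23 (4S,5R,6R,8R,9R,10R,13R,20R)-6,20:9,13-diepoxy-20-methoxy-4-phenyl-19-norlabdan-16,15-olide
Product: 25 (4S,5R,6R,8R,9R,10S,13R)-9,13-epoxy-6,20-dihydroxy-4-phenyl-19-norlabdan-16,15-olide, via bridged lactol 24 (not isolated)
Conditions: 1 M aq. HCl, THF, 25 °C; NaHCO3; then NaBH4, MeOH, 0 °C
Reagents that add atoms: water, O
Why: Aqueous acid hydrolyses the bridged methyl acetal to the lactol, whose hydroxy aldehyde tautomer is reduced by borohydride. Ring C is a di-tertiary ether and lactone D should tolerate both reagents at these temperatures; no stereocentre is touched.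

Step 19
Reactants: 25 (4S,5R,6R,8R,9R,10S,13R)-9,13-epoxy-6,20-dihydroxy-4-phenyl-19-norlabdan-16,15-olide
Product: 26 (4S,5R,6R,8R,9R,10S,13R)-20-acetoxy-9,13-epoxy-6-hydroxy-4-phenyl-19-norlabdan-16,15-olide
Conditions: Ac2O (1.1 equiv), pyridine, CH2Cl2, 0 °C
Reagents that add atoms: acetic anhydride, CC(=O)OC(C)=O
Why: Acylation of the primary hydroxyl should be much faster than that of the hindered secondary 6-hydroxyl.

Step 20
Reactants: 26 (4S,5R,6R,8R,9R,10S,13R)-20-acetoxy-9,13-epoxy-6-hydroxy-4-phenyl-19-norlabdan-16,15-olide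
Product: 27 (4S,5R,6R,8R,9R,10S,13R)-20-acetoxy-6-(chloroacetoxy)-9,13-epoxy-4-phenyl-19-norlabdan-16,15-olide
Conditions: (ClCH2CO)2O, pyridine, DMAP (cat.), CH2Cl2, 0 → 25 °C
Reagents that add atoms: chloroacetic anhydride, ClCC(=O)OC(=O)CCl
Why: Forced acylation of the 6-hydroxyl; the chloroacetate is inert to RuO4 and can later be removed beside an acetate.

Step 21
Reactants: 27 (4S,5R,6R,8R,9R,10S,13R)-20-acetoxy-6-(chloroacetoxy)-9,13-epoxy-4-phenyl-19-norlabdan-16,15-olide
Product: 28 (4S,5S,6R,8R,9R,10S,13R)-20-acetoxy-6-(chloroacetoxy)-9,13-epoxylabdan-16,15-olid-19-oic acid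
Conditions: RuCl3·xH2O (5 mol %), NaIO4 (excess), CCl4/MeCN/H2O, 25 °C
Reagents that add atoms: sodium periodate, [Na+].[O-]I(=O)(=O)=O; water, O
Why: Sharpless RuO4 degradation of a phenyl group to a carboxylic acid. C9 and C13 carry no hydrogen and every other oxygen-bearing carbon is acylated, so the arene is the only site of attack, and C4 keeps its configuration.

Step 22
Reactants: 28 (4S,5S,6R,8R,9R,10S,13R)-20-acetoxy-6-(chloroacetoxy)-9,13-epoxylabdan-16,15-olid-19-oic acid
Product: 29 (4S,5S,6R,8R,9R,10S,13R)-20-acetoxy-9,13-epoxy-6-hydroxylabdan-16,15-olid-19-oic acid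
Conditions: thiourea, NaHCO3, EtOH, 50 °C; aq. citric acid
Reagents that add atoms: none
Why: Thiourea alkylates at the CH2Cl group and cyclises onto the ester carbonyl, releasing the alcohol; the acetate has no such handle and stays.

Step 23
Reactants: 29 (4S,5S,6R,8R,9R,10S,13R)-20-acetoxy-9,13-epoxy-6-hydroxylabdan-16,15-olid-19-oic acid
Product: 30 (4S,5S,6R,8R,9R,10S,13R)-20-acetoxy-9,13-epoxylabdane-19,6:16,15-diolide (CNP0298733.1)
Conditions: 2,4,6-Cl3C6H2COCl, Et3N, THF, 25 °C; then DMAP, toluene, 80 °C
Reagents that add atoms: none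
Why: Yamaguchi lactonisation: the mixed anhydride is attacked by the neighbouring 6-hydroxyl under DMAP catalysis, and the irreversible acylation pays for the strain of the lactone.

## Compound list

1 | (4S)-4-benzyl-3-propanoyl-1,3-oxazolidin-2-one | CCC(=O)N1C(=O)OC[C@@H]1Cc1ccccc1 | starting material
2 | (4S)-4-benzyl-3-[(2R)-2-methylpent-4-enoyl]-1,3-oxazolidin-2-one | C=CC[C@@H](C)C(=O)N1C(=O)OC[C@@H]1Cc1ccccc1 | intermediate
3 | (2R)-2-methylpent-4-en-1-ol | C=CC[C@@H](C)CO | intermediate
4 | (2R)-2-methylpent-4-enal | C=CC[C@@H](C)C=O | intermediate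
5 | (3R)-1,1-dibromo-3-methylhexa-1,5-diene | C=CC[C@@H](C)C=C(Br)Br | intermediate
6 | (4R)-4-methylhept-6-en-2-yn-1-ol | C=CC[C@@H](C)C#CCO | intermediate
7 | (4R)-1-bromo-4-methylhept-6-en-2-yne | C=CC[C@@H](C)C#CCBr | intermediate
8 | (R)-malic acid | O[C@H](CC(=O)O)C(=O)O | starting material
9 | 2-[(2R,4R)-2-tert-butyl-5-oxo-1,3-dioxolan-4-yl]acetic acid (cis) | OC(=O)C[C@H]1O[C@@H](C(C)(C)C)OC1=O | intermediate
10 | (2R,5R)-2-tert-butyl-5-(2-hydroxyethyl)-1,3-dioxolan-4-one (not isolated) | OCC[C@H]1O[C@@H](C(C)(C)C)OC1=O | intermediate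
11 | (2R,5R)-2-tert-butyl-5-[2-(tert-butyldimethylsilyloxy)ethyl]-1,3-dioxolan-4-one | CC(C)(C)[Si](C)(C)OCC[C@H]1O[C@@H](C(C)(C)C)OC1=O | intermediate
12 | (2R,5R)-2-tert-butyl-5-[2-(tert-butyldimethylsilyloxy)ethyl]-5-[(4R)-4-methylhept-6-en-2-yn-1-yl]-1,3-dioxolan-4-one | CC(C)(C)[Si](C)(C)OCC[C@@]1(CC#C[C@H](C)CC=C)O[C@@H](C(C)(C)C)OC1=O | intermediate
13 | (3R)-3-hydroxy-3-[(4R)-4-methylhept-6-en-2-yn-1-yl]oxolan-2-one (not isolated) | C=CC[C@@H](C)C#CC[C@@]1(O)CCOC1=O | intermediate
14 | (2S,5R)-2-methoxy-2-[(2R)-pent-4-en-2-yl]-1,7-dioxaspiro[4.4]nonan-6-one (2S shown; 2R epimer also present) | C=CC[C@@H](C)[C@]1(OC)CC[C@]2(CCOC2=O)O1 | intermediate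
15 | (3R)-3-[(2S,5R)-2-methoxy-6-oxo-1,7-dioxaspiro[4.4]nonan-2-yl]butanal (ketal epimer also present) | O=CC[C@@H](C)[C@]1(OC)CC[C@]2(CCOC2=O)O1 | intermediate
16 | 3-methylcyclohex-2-en-1-one | CC1=CC(=O)CCC1 | starting material
17 | trimethyl{[(3S)-3-methyl-3-phenylcyclohex-1-en-1-yl]oxy}silane | C[Si](C)(C)OC1=C[C@@](C)(c2ccccc2)CCC1 | intermediate
18 | (2S,3S)-2-{(1R,3R)-3-[(2S,5R)-2-methoxy-6-oxo-1,7-dioxaspiro[4.4]nonan-2-yl]-1-[(trimethylsilyl)oxy]butyl}-3-methyl-3-phenylcyclohexan-1-one | O=C1CCC[C@](C)(c2ccccc2)[C@H]1[C@H](O[Si](C)(C)C)C[C@@H](C)[C@]3(OC)CC[C@]4(CCOC4=O)O3 | intermediate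
19 | (2S,5R)-2-methoxy-2-{(2R,4R)-4-[(1R,2S)-6-(methoxymethylidene)-2-methyl-2-phenylcyclohexyl]-4-[(trimethylsilyl)oxy]butan-2-yl}-1,7-dioxaspiro[4.4]nonan-6-one (E/Z mixture) | COC=C1CCC[C@](C)(c2ccccc2)[C@H]1[C@H](O[Si](C)(C)C)C[C@@H](C)[C@]3(OC)CC[C@]4(CCOC4=O)O3 | intermediate
20 | (2S,3S)-2-{(1R,3R)-3-[(2S,5R)-2-methoxy-6-oxo-1,7-dioxaspiro[4.4]nonan-2-yl]-1-[(trimethylsilyl)oxy]butyl}-3-methyl-3-phenylcyclohexane-1-carbaldehyde (C1 epimers; not isolated) | O=CC1CCC[C@](C)(c2ccccc2)[C@H]1[C@H](O[Si](C)(C)C)C[C@@H](C)[C@]3(OC)CC[C@]4(CCOC4=O)O3 | intermediate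
21 | (2S,5R)-2-{(2R)-1-[(1R,7S,7aS)-3-hydroxy-7-methyl-7-phenyloctahydro-2-benzofuran-1-yl]propan-2-yl}-2-methoxy-1,7-dioxaspiro[4.4]nonan-6-one (mixture at C3 and C3a) | OC1C2CCC[C@](C)(c3ccccc3)[C@H]2[C@H](O1)C[C@@H](C)[C@]4(OC)CC[C@]5(CCOC5=O)O4 | intermediate
22 | (2S,5R)-2-methoxy-2-{(2R)-1-[(1R,7S,7aR)-7-methyl-7-phenyl-1,4,5,6,7,7a-hexahydro-2-benzofuran-1-yl]propan-2-yl}-1,7-dioxaspiro[4.4]nonan-6-one (C9 epimers) | C1=C2CCC[C@](C)(c3ccccc3)[C@H]2[C@H](O1)C[C@@H](C)[C@]4(OC)CC[C@]5(CCOC5=O)O4 | intermediate
23 | (4S,5R,6R,8R,9R,10R,13R,20R)-6,20:9,13-diepoxy-20-methoxy-4-phenyl-19-norlabdan-16,15-olide (either C20 anomer) | CO[C@@H]1O[C@@H]2C[C@@H](C)[C@]3(CC[C@]4(CCOC4=O)O3)[C@]15CCC[C@](C)(c6ccccc6)[C@@H]25 | intermediate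
24 | (4S,5R,6R,8R,9R,10R,13R)-6,20:9,13-diepoxy-20-hydroxy-4-phenyl-19-norlabdan-16,15-olide (lactol anomers; not isolated) | OC1O[C@@H]2C[C@@H](C)[C@]3(CC[C@]4(CCOC4=O)O3)[C@]15CCC[C@](C)(c6ccccc6)[C@@H]25 | intermediate
25 | (4S,5R,6R,8R,9R,10S,13R)-9,13-epoxy-6,20-dihydroxy-4-phenyl-19-norlabdan-16,15-olide | OC[C@@]12CCC[C@](C)(c3ccccc3)[C@H]2[C@H](O)C[C@@H](C)[C@]14CC[C@]1(CCOC1=O)O4 | intermediate
26 | (4S,5R,6R,8R,9R,10S,13R)-20-acetoxy-9,13-epoxy-6-hydroxy-4-phenyl-19-norlabdan-16,15-olide | CC(=O)OC[C@@]12CCC[C@](C)(c3ccccc3)[C@H]2[C@H](O)C[C@@H](C)[C@]14CC[C@]1(CCOC1=O)O4 | intermediate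
27 | (4S,5R,6R,8R,9R,10S,13R)-20-acetoxy-6-(chloroacetoxy)-9,13-epoxy-4-phenyl-19-norlabdan-16,15-olide | CC(=O)OC[C@@]12CCC[C@](C)(c3ccccc3)[C@H]2[C@H](OC(=O)CCl)C[C@@H](C)[C@]14CC[C@]1(CCOC1=O)O4 | intermediate
28 | (4S,5S,6R,8R,9R,10S,13R)-20-acetoxy-6-(chloroacetoxy)-9,13-epoxylabdan-16,15-olid-19-oic acid | CC(=O)OC[C@@]12CCC[C@](C)(C(=O)O)[C@H]2[C@H](OC(=O)CCl)C[C@@H](C)[C@]14CC[C@]1(CCOC1=O)O4 | intermediate
29 | (4S,5S,6R,8R,9R,10S,13R)-20-acetoxy-9,13-epoxy-6-hydroxylabdan-16,15-olid-19-oic acid | CC(=O)OC[C@@]12CCC[C@](C)(C(=O)O)[C@H]2[C@H](O)C[C@@H](C)[C@]14CC[C@]1(CCOC1=O)O4 | intermediate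
30 | (4S,5S,6R,8R,9R,10S,13R)-20-acetoxy-9,13-epoxylabdane-19,6:16,15-diolide (CNP0298733.1) | CC(=O)OC[C@@]12CCC[C@]3(C)C(=O)O[C@H](C[C@@H](C)[C@]14CC[C@]1(CCOC1=O)O4)[C@@H]23 | target

## Step count and least certain steps

Total: 23 steps. Longest linear sequence: 20 steps (steps 1–6, 9–11 and 13–23).

**Step 17 (key step).** The likely failure is slow ring closure: C9 must reach the face of C10 flanked by the quaternary C4 and its axial methyl group, and two fully substituted carbons are joined. Loss of H8 from the C9 cation (which would scramble C8) or acid-induced decomposition of the strained enol ether could then compete. Fallback: give up the pre-formed dihydrofuran and cyclise the open-chain methyl enol ether 19 with Me3SiOTf and 2,6-di-tert-butyl-4-methylpyridine in CH2Cl2 at −78 °C. Ring B then closes first, by axial attack on ring A at C10 in a less constrained chair, and the C20 oxocarbenium ion is captured by the O6 silyl ether with loss of Me3SiOMe, returning the route to 23 without 20–22. The cost is that C10 is then set by the chair and no longer by the tether.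

**Step 13.** The naked enolate may deprotonate the enolisable aldehyde, the aldol may revert before silyl transfer, or the C5/C6 selectivity may be poor because both rely on one open transition state. Fallback from 17: MeLi in THF at 0 °C gives the lithium enolate, which is transmetallated with ClTi(OiPr)3 at −78 °C and treated with 15. Titanium triisopropoxide enolates of cyclic ketones add to aldehydes syn-selectively through a closed transition state and are too weakly Lewis acidic to ionise the ketal. The free aldol (2S,3S)-2-{(1R,3R)-1-hydroxy-3-[(2S,5R)-2-methoxy-6-oxo-1,7-dioxaspiro[4.4]nonan-2-yl]butyl}-3-methyl-3-phenylcyclohexan-1-one F1 is then silylated (Me3SiCl, imidazole) to return to 18.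

**Step 14.** The ylide may act as a base on the hindered ketone, leading to epimerisation at C5 or β-elimination of the silyloxy group, or olefination may simply be slow. Fallback from 18: non-basic methylenation with the Tebbe reagent Cp2Ti(μ-Cl)(μ-CH2)AlMe2 (pyridine, THF, −40 °C) gives (2S,5R)-2-methoxy-2-{(2R,4R)-4-[(1S,2S)-2-methyl-6-methylidene-2-phenylcyclohexyl]-4-[(trimethylsilyl)oxy]butan-2-yl}-1,7-dioxaspiro[4.4]nonan-6-one F2. Hydroboration with 9-BBN and oxidation with NaBO3·4H2O gives the primary alcohol (2S,5R)-2-{(2R,4R)-4-[(1S,2S)-6-(hydroxymethyl)-2-methyl-2-phenylcyclohexyl]-4-[(trimethylsilyl)oxy]butan-2-yl}-2-methoxy-1,7-dioxaspiro[4.4]nonan-6-one F3, and Dess–Martin oxidation gives the silyloxy aldehyde 20, which the fluoride stage of step 15 converts to 21.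

**Step 23.** Under the basic conditions the acetyl group may migrate from O20 to O6, or intermolecular acylation may win because the lactone closes against strain. Fallback from 28: activate the acid while O6 is still protected, as the S-pyridin-2-yl (4S,5S,6R,8R,9R,10S,13R)-20-acetoxy-6-(chloroacetoxy)-9,13-epoxylabdan-16,15-olide-19-thioate F4 (2,2′-dipyridyl disulfide, PPh3, toluene). Thiourea and NaHCO3 then remove the chloroacetate, and the freed 6-hydroxyl closes onto the thioester under neutral conditions (AgOTf if needed), giving 30 directly without 29.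

**Step 12.** O-silylation of the aluminium enolate may be incomplete, or the enol silane may be partly hydrolysed on work-up, and the enantiomeric purity cannot be upgraded at this stage. Fallback from 16: run the same conjugate addition but quench the enolate with Ac2O to the isolable (3S)-3-methyl-3-phenylcyclohex-1-en-1-yl acetate F5, purify it, and regenerate the enolate with MeLi (2 equiv, THF, 0 °C) before trapping with Me3SiCl to reach 17.

## Further compounds

F0 | step 17 | none | none
F1 | step 13 | (2S,3S)-2-{(1R,3R)-1-hydroxy-3-[(2S,5R)-2-methoxy-6-oxo-1,7-dioxaspiro[4.4]nonan-2-yl]butyl}-3-methyl-3-phenylcyclohexan-1-one | O=C1CCC[C@](C)(c2ccccc2)[C@H]1[C@H](O)C[C@@H](C)[C@]3(OC)CC[C@]4(CCOC4=O)O3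
F2 | step 14 | (2S,5R)-2-methoxy-2-{(2R,4R)-4-[(1S,2S)-2-methyl-6-methylidene-2-phenylcyclohexyl]-4-[(trimethylsilyl)oxy]butan-2-yl}-1,7-dioxaspiro[4.4]nonan-6-one | C=C1CCC[C@](C)(c2ccccc2)[C@H]1[C@H](O[Si](C)(C)C)C[C@@H](C)[C@]3(OC)CC[C@]4(CCOC4=O)O3
F3 | step 14 | (2S,5R)-2-{(2R,4R)-4-[(1S,2S)-6-(hydroxymethyl)-2-methyl-2-phenylcyclohexyl]-4-[(trimethylsilyl)oxy]butan-2-yl}-2-methoxy-1,7-dioxaspiro[4.4]nonan-6-one (C6 epimers of the cyclohexane) | OCC1CCC[C@](C)(c2ccccc2)[C@H]1[C@H](O[Si](C)(C)C)C[C@@H](C)[C@]3(OC)CC[C@]4(CCOC4=O)O3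
F4 | step 23 | S-pyridin-2-yl (4S,5S,6R,8R,9R,10S,13R)-20-acetoxy-6-(chloroacetoxy)-9,13-epoxylabdan-16,15-olide-19-thioate | CC(=O)OC[C@@]12CCC[C@](C)(C(=O)Sc3ccccn3)[C@H]2[C@H](OC(=O)CCl)C[C@@H](C)[C@]14CC[C@]1(CCOC1=O)O4
F5 | step 12 | (3S)-3-methyl-3-phenylcyclohex-1-en-1-yl acetate | CC(=O)OC1=C[C@@](C)(c2ccccc2)CCC1
A1 | alternative 1 | C13 diazo thioester with the C9 allyl ether on the tricyclic 19,6-lactone | CC(=O)OC[C@@]12CCC[C@]3(C)C(=O)O[C@H](C[C@@H](C)[C@]1(OCC=C)CCC(=[N+]=[N-])C(=O)SCC)[C@@H]23
A2 | alternative 1 | spiro oxolane with C13 bearing allyl (future C14–C15) and the thioester (future C16) | CC(=O)OC[C@@]12CCC[C@]3(C)C(=O)O[C@H](C[C@@H](C)[C@]14CC[C@@](CC=C)(C(=O)SCC)O4)[C@@H]23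
A3 | alternative 2 | triene with the Z-diene C3=C2–C1=C10 and the C4=C5 enoate linked through C6–C9 | CC(=O)OC/C(=C/C=C)[C@@]1(CC[C@]2(CCOC2=O)O1)[C@H](C)C[C@@H](O[Si](CC)(CC)CC)/C=C(\C)C(=O)OCc1ccccc1
A4 | alternative 2 | tetracyclic adduct with the C1=C2 alkene, C19 benzyl ester and O6 triethylsilyl ether | CC(=O)OC[C@@]12C=CC[C@](C)(C(=O)OCc3ccccc3)[C@H]2[C@H](O[Si](CC)(CC)CC)C[C@@H](C)[C@]14CC[C@]1(CCOC1=O)O4
A5 | alternative 3 | 6-hydroxy decalin with the C10 methyl group, C9 dioxolane ketal and C19 methyl ester | C[C@]12CCC[C@](C)(C(=O)OC)[C@H]1[C@H](O)C[C@@H](C)C23OCCO3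
A6 | alternative 3 | 6,20-epoxide (bridging oxolane O6–C20) | C1O[C@@H]2C[C@@H](C)C3(OCCO3)[C@]14CCC[C@](C)(C(=O)OC)[C@@H]24
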